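**Retrosynthetic overview**
- The free 5-OH is unmasked last, by hydrogenolysis of a benzyl ether.
- Both indoles come from 3-aryl-3-hydroxyoxindoles by one global borane reduction with dehydrative aromatisation.
- Key C–C bonds: each indole C3–aryl bond is made by adding a metallated tetramethoxybenzene to the C3 ketone of an isatin. The isatin serves as an indol-3-yl cation equivalent, so two carbons that are both innately nucleophilic (indole C3 and the electron-rich arene carbon) are joined.
- The two different isatins are added one after the other in one pot to 1,4-dibromo-2,3,5,6-tetramethoxybenzene, which is made from 1,2,4,5-tetramethoxybenzene.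
- No ring is built: the benzene core and both indole bicycles are bought intact, and the two pyrrole rings are aromatised together in the reduction step.

Assumption: the target has no stereocentre and no chiral axis (each biaryl axis lies in a mirror plane of the symmetric central ring), so "single enantiomer" means the achiral compound itself; 6-methoxyisatin and 5-(benzyloxy)isatin are taken as purchasable building blocks.

**Step 1**
Reactants: 1 1,2,4,5-tetramethoxybenzene
Product: 3 1,4-dibromo-2,3,5,6-tetramethoxybenzene, via 3-bromo-1,2,4,5-tetramethoxybenzene 2 (not isolated)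
Conditions: NBS (2.2 equiv), MeCN, 0 °C to rt, dark
Reagents that add atoms: N-bromosuccinimide, O=C1CCC(=O)N1Br
Why: Electrophilic aromatic bromination at the only two free positions, each activated by two ortho methoxy groups; NBS in MeCN is a mild polar bromine source that limits oxidative demethylation to the quinone.

**Step 2**
Reactants: 3 1,4-dibromo-2,3,5,6-tetramethoxybenzene; 4 6-methoxyisatin (6-methoxy-1H-indole-2,3-dione); 5 5-(benzyloxy)isatin (5-(benzyloxy)-1H-indole-2,3-dione)
Product: 11 5-(benzyloxy)-3-hydroxy-3-[4-(3-hydroxy-6-methoxy-2-oxoindolin-3-yl)-2,3,5,6-tetramethoxyphenyl]indolin-2-one (diastereomer mixture; both carbinol centres unassigned), via sodium 6-methoxyisatinate 6 (not isolated), via bromoaryllithium 7 (not isolated), via bromoaryl carbinolate 8 (not isolated), via lithiated carbinolate 9 (not isolated), via sodium 5-benzyloxyisatinate 10 (not isolated)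
Conditions: separate flasks: 4 (1.0 equiv) + NaH (1.05 equiv), THF, 0 °C; 5 (1.1 equiv) + NaH (1.1 equiv), THF, 0 °C. Main flask: 3, n-BuLi (1.0 equiv), THF, −78 °C; add 6, −78 to −20 °C; re-cool, n-BuLi (1.05 equiv), −78 °C; add 10, −78 to 0 °C; sat. aq NH4Cl
Reagents that add atoms: none
Why: Sequential bromine–lithium exchange and 1,2-addition of each aryllithium to the C3 ketone of an N-sodio isatin (the isatin acting as an indol-3-yl cation equivalent, reversed polarity at the normally nucleophilic indole C3); mono-exchange is clean because a second exchange would need an aryl dianion, the amidate and alkoxide sites are inert to n-BuLi, and the two carbinol stereocentres form unselectively and are erased in step 3.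

**Step 3**
Reactants: 11 the bis(3-hydroxyoxindole) from step 2
Product: 13 5-(benzyloxy)-3-[2,3,5,6-tetramethoxy-4-(6-methoxy-1H-indol-3-yl)phenyl]-1H-indole, via bis(indolin-3-ol) 12 (not isolated)
Conditions: BH3·THF (10 equiv), THF, 0 °C to 65 °C; then MeOH, 60 °C; brief wash with 0.5 M HCl
Reagents that add atoms: none
Why: Borane reduction of both secondary lactams to indolin-3-ols followed by dehydrative aromatisation (the classical dioxindole-to-indole reduction) gives both indoles and destroys both stereocentres, while the aryl methyl ethers and the benzyl ether are inert to BH3.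

**Step 4**
Reactants: 13 the benzyl-protected bis-indole
Product: 14 3-[2,3,5,6-tetramethoxy-4-(6-methoxy-1H-indol-3-yl)phenyl]-1H-indol-5-ol (CNP0234672.0)
Conditions: H2 (1 atm), Pd/C (10 wt% palladium on carbon), EtOAc–EtOH, rt, degassed solvents
Reagents that add atoms: none
Why: Catalytic hydrogenolysis of the benzyl aryl ether under neutral conditions leaves the indole rings and methyl ethers untouched; the product is achiral, so no stereocentre is at stake.

**Compound list**
1 | 1,2,4,5-tetramethoxybenzene | COc1cc(OC)c(OC)cc1OC | starting material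
2 | 3-bromo-1,2,4,5-tetramethoxybenzene | COc1cc(OC)c(OC)c(Br)c1OC | intermediate
3 | 1,4-dibromo-2,3,5,6-tetramethoxybenzene | COc1c(Br)c(OC)c(OC)c(Br)c1OC | intermediate
4 | 6-methoxyisatin | COc1ccc2c(c1)NC(=O)C2=O | starting material
5 | 5-(benzyloxy)isatin | O=C1Nc2ccc(OCc3ccccc3)cc2C1=O | starting material
6 | sodium 6-methoxyisatin-1-ide | COc1ccc2c(c1)[N-]C(=O)C2=O.[Na+] | intermediate
7 | (4-bromo-2,3,5,6-tetramethoxyphenyl)lithium | [Li]c1c(OC)c(OC)c(Br)c(OC)c1OC | intermediate
8 | lithium sodium salt (O-alkoxide, N-amidate) of 3-(4-bromo-2,3,5,6-tetramethoxyphenyl)-3-hydroxy-6-methoxyindolin-2-one, racemic | COc1ccc2c(c1)[N-]C(=O)C2([O-])c1c(OC)c(OC)c(Br)c(OC)c1OC.[Li+].[Na+] | intermediate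
9 | aryl-lithiated form of 8 (C–Li in place of C–Br), racemic | COc1ccc2c(c1)[N-]C(=O)C2([O-])c1c(OC)c(OC)c([Li])c(OC)c1OC.[Li+].[Na+] | intermediate
10 | sodium 5-(benzyloxy)isatin-1-ide | O=C1[N-]c2ccc(OCc3ccccc3)cc2C1=O.[Na+] | intermediate
11 | 5-(benzyloxy)-3-hydroxy-3-[4-(3-hydroxy-6-methoxy-2-oxoindolin-3-yl)-2,3,5,6-tetramethoxyphenyl]indolin-2-one, diastereomer mixture | COc1ccc2c(c1)NC(=O)C2(O)c1c(OC)c(OC)c(c(OC)c1OC)C1(O)C(=O)Nc2ccc(OCc3ccccc3)cc21 | intermediate
12 | 5-(benzyloxy)-3-[4-(3-hydroxy-6-methoxyindolin-3-yl)-2,3,5,6-tetramethoxyphenyl]indolin-3-ol, diastereomer mixture | COc1ccc2c(c1)NCC2(O)c1c(OC)c(OC)c(c(OC)c1OC)C1(O)CNc2ccc(OCc3ccccc3)cc21 | intermediate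
13 | 5-(benzyloxy)-3-[2,3,5,6-tetramethoxy-4-(6-methoxy-1H-indol-3-yl)phenyl]-1H-indole | COc1ccc2c(-c3c(OC)c(OC)c(-c4c[nH]c5ccc(OCc6ccccc6)cc45)c(OC)c3OC)c[nH]c2c1 | intermediate
14 | 3-[2,3,5,6-tetramethoxy-4-(6-methoxy-1H-indol-3-yl)phenyl]-1H-indol-5-ol | COc1ccc2c(-c3c(OC)c(OC)c(-c4c[nH]c5ccc(O)cc45)c(OC)c3OC)c[nH]c2c1 | target

**Totals**
Total step count: 4. Longest linear sequence: 4 (1 → 3 → 11 → 13 → 14; the isatins 4 and 5 enter in step 2).

**Steps most likely to fail, with fallbacks**

Step 2 is the riskiest. The polyanionic intermediates may be poorly soluble, the hindered aryllithium may transfer an electron to the isatinate instead of adding, and imperfect stoichiometry would give symmetrical bis-adducts. The fallback sets out from 3 and comes back at 13, completing one indole before the second bond is made: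
- Stop after the first addition (3, n-BuLi, then 6, NH4Cl) and isolate 3-(4-bromo-2,3,5,6-tetramethoxyphenyl)-3-hydroxy-6-methoxyindolin-2-one F1.
- Reduce F1 with BH3·THF, through 3-(4-bromo-2,3,5,6-tetramethoxyphenyl)-6-methoxyindolin-3-ol F2 (not isolated), to 3-(4-bromo-2,3,5,6-tetramethoxyphenyl)-6-methoxy-1H-indole F3.
- Treat F3 with NaH, then n-BuLi at −78 °C, to give the N-sodio aryllithium sodium 3-(4-lithio-2,3,5,6-tetramethoxyphenyl)-6-methoxyindol-1-ide F4 (not isolated).
- Add 10 to obtain 5-(benzyloxy)-3-hydroxy-3-[2,3,5,6-tetramethoxy-4-(6-methoxy-1H-indol-3-yl)phenyl]indolin-2-one F5.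
- Reduce F5 with BH3·THF, through 5-(benzyloxy)-3-[2,3,5,6-tetramethoxy-4-(6-methoxy-1H-indol-3-yl)phenyl]indolin-3-ol F6 (not isolated), to 13.

Step 3 is next. The double reduction may stall at a hydroxy-lactam or over-reduce to an indoline. The fallback sets out from 11 and comes back at 13, separating the two deoxygenations:
- Ionic deoxygenation of both tertiary carbinols with Et3SiH and TFA in CH2Cl2 (0 °C to rt) gives 5-(benzyloxy)-3-[2,3,5,6-tetramethoxy-4-(6-methoxy-2-oxoindolin-3-yl)phenyl]indolin-2-one F7.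
- Partial lactam reduction with i-Bu2AlH in THF–toluene (0 °C to rt) gives the bis(2-hydroxyindoline) 5-(benzyloxy)-3-[4-(2-hydroxy-6-methoxyindolin-3-yl)-2,3,5,6-tetramethoxyphenyl]indolin-2-ol F8 (not isolated), which loses water on mildly acidic work-up to give 13.

Step 1 is third. The very electron-rich arene may be oxidised by the bromine source to 2,5-dimethoxy-1,4-benzoquinone instead of being brominated. The fallback sets out from 1 and comes back at 11, replacing halogen–metal exchange by directed ortho-metalation: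
- Lithiate 1 with n-BuLi in THF (0 °C to rt) to (2,3,5,6-tetramethoxyphenyl)lithium F9 (not isolated).
- Add F9 to 6 at −78 °C and work up to 3-hydroxy-6-methoxy-3-(2,3,5,6-tetramethoxyphenyl)indolin-2-one F10.
- Mask N–H and O–H of F10 with NaH (2.1 equiv), then metalate the remaining C–H flanked by two methoxy groups with n-BuLi and TMEDA (−20 to 0 °C) to give the disodium salt of 3-(4-lithio-2,3,5,6-tetramethoxyphenyl)-3-oxido-6-methoxyindolin-2-one F11 (not isolated).
- Add 10 and quench with NH4Cl to reach 11.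

**Further compounds**
F1 | step 2 | 3-(4-bromo-2,3,5,6-tetramethoxyphenyl)-3-hydroxy-6-methoxyindolin-2-one, racemic | COc1ccc2c(c1)NC(=O)C2(O)c1c(OC)c(OC)c(Br)c(OC)c1OC
F2 | step 2 | 3-(4-bromo-2,3,5,6-tetramethoxyphenyl)-6-methoxyindolin-3-ol, racemic | COc1ccc2c(c1)NCC2(O)c1c(OC)c(OC)c(Br)c(OC)c1OC
F3 | step 2 | 3-(4-bromo-2,3,5,6-tetramethoxyphenyl)-6-methoxy-1H-indole | COc1ccc2c(-c3c(OC)c(OC)c(Br)c(OC)c3OC)c[nH]c2c1
F4 | step 2 | sodium 3-(4-lithio-2,3,5,6-tetramethoxyphenyl)-6-methoxyindol-1-ide | COc1ccc2c(-c3c(OC)c(OC)c([Li])c(OC)c3OC)c[n-]c2c1.[Na+]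
F5 | step 2 | 5-(benzyloxy)-3-hydroxy-3-[2,3,5,6-tetramethoxy-4-(6-methoxy-1H-indol-3-yl)phenyl]indolin-2-one, racemic | COc1ccc2c(-c3c(OC)c(OC)c(c(OC)c3OC)C3(O)C(=O)Nc4ccc(OCc5ccccc5)cc43)c[nH]c2c1
F6 | step 2 | 5-(benzyloxy)-3-[2,3,5,6-tetramethoxy-4-(6-methoxy-1H-indol-3-yl)phenyl]indolin-3-ol, racemic | COc1ccc2c(-c3c(OC)c(OC)c(c(OC)c3OC)C3(O)CNc4ccc(OCc5ccccc5)cc43)c[nH]c2c1
F7 | step 3 | 5-(benzyloxy)-3-[2,3,5,6-tetramethoxy-4-(6-methoxy-2-oxoindolin-3-yl)phenyl]indolin-2-one, diastereomer mixture | COc1ccc2c(c1)NC(=O)C2c1c(OC)c(OC)c(c(OC)c1OC)C1C(=O)Nc2ccc(OCc3ccccc3)cc21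
F8 | step 3 | 5-(benzyloxy)-3-[4-(2-hydroxy-6-methoxyindolin-3-yl)-2,3,5,6-tetramethoxyphenyl]indolin-2-ol, diastereomer mixture | COc1ccc2c(c1)NC(O)C2c1c(OC)c(OC)c(c(OC)c1OC)C1C(O)Nc2ccc(OCc3ccccc3)cc21
F9 | step 1 | (2,3,5,6-tetramethoxyphenyl)lithium | [Li]c1c(OC)c(OC)cc(OC)c1OC
F10 | step 1 | 3-hydroxy-6-methoxy-3-(2,3,5,6-tetramethoxyphenyl)indolin-2-one, racemic | COc1ccc2c(c1)NC(=O)C2(O)c1c(OC)c(OC)cc(OC)c1OC
F11 | step 1 | disodium salt (O-alkoxide, N-amidate) of 3-(4-lithio-2,3,5,6-tetramethoxyphenyl)-3-hydroxy-6-methoxyindolin-2-one, racemic | COc1ccc2c(c1)[N-]C(=O)C2([O-])c1c(OC)c(OC)c([Li])c(OC)c1OC.[Na+].[Na+]
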